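Assumption: the target SMILES has no stereodescriptor and the molecule has no stereocentre, and the 3–6'' axis is unspecified, so no stereocontrol is needed (a slowly rotating axis would simply give the racemate).

Unit 1 is the 5-hydroxy-7-methoxy-2-(4-methoxyphenyl)chromen-4-one half, linked through C3. Unit 2 is the apigenin half, linked through C6''.

**Retrosynthetic overview**
1. Target ⇐ one Lewis-acid deprotection of a biflavone carrying two benzyl ethers and two peri-methoxy groups.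
2. That biflavone ⇐ one Pd-mediated annulative arylation that forms the C3–C6'' bond and the O1–C2 bond (ring C of unit 1) together, from a 6-iodoflavone and an o-hydroxyaryl ynone. Two finished flavones are never cross-coupled.
3. 6-Iodoflavone ⇐ apigenin (all three rings of unit 2 purchased), by 7,4'-dibenzylation, C6 iodination directed by the free 5-OH, then 5-O-methylation.
4. Ynone ⇐ 2-hydroxy-4,6-dimethoxybenzaldehyde + 4-ethynylanisole (acetylide addition, then MnO2).
5. Ring order: unit 2 is preformed; ring C of unit 1 is closed last, in the coupling step.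

**Route**

Step 1
Reactants: 1 apigenin
Product: 2 7-(benzyloxy)-2-[4-(benzyloxy)phenyl]-5-hydroxy-4H-chromen-4-one
Conditions: BnBr (2.3 equiv), K2CO3 (3 equiv), DMF, 50 °C
Reagents that add atoms: benzyl bromide BrCc1ccccc1
Why: Williamson ether synthesis; the acidic 7- and 4'-OH are alkylated while the 5-OH, hydrogen-bonded to the C4 carbonyl, stays free.

Step 2
Reactants: 2 7-(benzyloxy)-2-[4-(benzyloxy)phenyl]-5-hydroxy-4H-chromen-4-one
Product: 3 7-(benzyloxy)-2-[4-(benzyloxy)phenyl]-5-hydroxy-6-iodo-4H-chromen-4-one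
Conditions: benzyltrimethylammonium dichloroiodate (1.1 equiv), CaCO3, CH2Cl2–MeOH, rt
Reagents that add atoms: benzyltrimethylammonium dichloroiodate C[N+](C)(C)Cc1ccccc1.Cl[I-]Cl
Why: Electrophilic aromatic iodination (SEAr); in 5-hydroxy-7-alkoxyflavones the free, hydrogen-bonded 5-OH steers a mild iodonium donor to C6 (the 5-O-alkyl series goes to C8), and ring B, deactivated through the pyrone, is left alone.

Step 3
Reactants: 3 7-(benzyloxy)-2-[4-(benzyloxy)phenyl]-5-hydroxy-6-iodo-4H-chromen-4-one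
Product: 4 7-(benzyloxy)-2-[4-(benzyloxy)phenyl]-6-iodo-5-methoxy-4H-chromen-4-one
Conditions: MeI (5 equiv), K2CO3, DMF, 60 °C
Reagents that add atoms: iodomethane CI
Why: Williamson O-methylation under forcing conditions overcomes the hydrogen bond of the 5-OH and caps it with the smallest group, so no ortho-phenoxide interferes with oxidative addition in step 6.

Step 4
Reactants: 5 4-ethynylanisole; 6 2-hydroxy-4,6-dimethoxybenzaldehyde
Product: 8 rac-1-(2-hydroxy-4,6-dimethoxyphenyl)-3-(4-methoxyphenyl)prop-2-yn-1-ol, via lithium (4-methoxyphenyl)acetylide 7 (not isolated)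
Conditions: 5 (3.2 equiv), n-BuLi (3.1 equiv), THF, −78 °C; then 6, −78 °C → rt; sat. aq NH4Cl
Reagents that add atoms: none
Why: 1,2-Addition of a lithium acetylide to an aldehyde; the first equivalent of 7 only deprotonates the phenol and the excess adds to the phenoxide-aldehyde on warming, giving a racemic carbinol centre that is erased in step 5.

Step 5
Reactants: 8 rac-1-(2-hydroxy-4,6-dimethoxyphenyl)-3-(4-methoxyphenyl)prop-2-yn-1-ol
Product: 9 1-(2-hydroxy-4,6-dimethoxyphenyl)-3-(4-methoxyphenyl)prop-2-yn-1-one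
Conditions: activated MnO2 (15 equiv), CH2Cl2, rt
Reagents that add atoms: none
Why: MnO2 oxidation of a benzylic and propargylic carbinol leaves the phenol untouched, and the ynone is stabilised by its OH···O=C hydrogen bond.

Step 6
Reactants: 4 7-(benzyloxy)-2-[4-(benzyloxy)phenyl]-6-iodo-5-methoxy-4H-chromen-4-one; 9 1-(2-hydroxy-4,6-dimethoxyphenyl)-3-(4-methoxyphenyl)prop-2-yn-1-one
Product: 10 7-(benzyloxy)-2-[4-(benzyloxy)phenyl]-6-[5,7-dimethoxy-2-(4-methoxyphenyl)-4-oxo-4H-chromen-3-yl]-5-methoxy-4H-chromen-4-one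
Conditions: Pd2(dba)3 (5 mol %), SPhos (2-dicyclohexylphosphino-2',6'-dimethoxybiphenyl, 12 mol %), K3PO4 (2.5 equiv), toluene, 90 °C; 9 (1.5 equiv) added over 6 h
Reagents that add atoms: none
Why: Proposed new method: zerovalent palladium inserts into the C–I bond of 4 to give a monoligated arylpalladium iodide (divalent palladium) that binds the ynone triple bond as a π-acid; the neutral, chelated phenol, too weak a nucleophile to add to the free ynone in toluene over insoluble K3PO4, then adds anti and 6-endo-dig at the β-carbon (the Michael terminus bearing the p-anisyl group) to give a flavon-3-yl(aryl)palladium species whose reductive elimination forges the C3–C6'' bond as ring C of unit 1 closes, slow addition of 9 keeping the arylpalladium resting state in excess over uncomplexed ynone; the closest known reaction type is the Cacchi oxypalladation–reductive elimination of o-alkynylphenols with aryl halides (2,3-disubstituted benzofurans) and its aminopalladative indole counterpart; no stereocentre is formed.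

Step 7
Reactants: 10 7-(benzyloxy)-2-[4-(benzyloxy)phenyl]-6-[5,7-dimethoxy-2-(4-methoxyphenyl)-4-oxo-4H-chromen-3-yl]-5-methoxy-4H-chromen-4-one
Product: 11 5,7-dihydroxy-6-[5-hydroxy-7-methoxy-2-(4-methoxyphenyl)-4-oxo-4H-chromen-3-yl]-2-(4-hydroxyphenyl)-4H-chromen-4-one (CNP0273448.0)
Conditions: BCl3 (1 M in CH2Cl2, 10 equiv), pentamethylbenzene (6 equiv), CH2Cl2, −78 °C → rt; then H2O
Reagents that add atoms: none
Why: Lewis-acid ether cleavage; BCl3 ionises the two aryl benzyl ethers (the benzyl cation is trapped by pentamethylbenzene, so the electron-rich rings are not C-benzylated) and, through six-membered chelation to the C4 and C4'' carbonyls, removes only the two peri (5- and 5''-) methyl ethers, leaving the unchelated 7- and 4'-methoxy groups.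

**Compound list**

1 | apigenin | O=c1cc(-c2ccc(O)cc2)oc2cc(O)cc(O)c12 | starting material
2 | 7-(benzyloxy)-2-[4-(benzyloxy)phenyl]-5-hydroxy-4H-chromen-4-one | O=c1cc(-c2ccc(OCc3ccccc3)cc2)oc2cc(OCc3ccccc3)cc(O)c12 | intermediate
3 | 7-(benzyloxy)-2-[4-(benzyloxy)phenyl]-5-hydroxy-6-iodo-4H-chromen-4-one | O=c1cc(-c2ccc(OCc3ccccc3)cc2)oc2cc(OCc3ccccc3)c(I)c(O)c12 | intermediate
4 | 7-(benzyloxy)-2-[4-(benzyloxy)phenyl]-6-iodo-5-methoxy-4H-chromen-4-one | O=c1cc(-c2ccc(OCc3ccccc3)cc2)oc2cc(OCc3ccccc3)c(I)c(OC)c12 | intermediate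
5 | 4-ethynylanisole (1-ethynyl-4-methoxybenzene) | C#Cc1ccc(OC)cc1 | starting material
6 | 2-hydroxy-4,6-dimethoxybenzaldehyde | O=Cc1c(O)cc(OC)cc1OC | starting material
7 | lithium (4-methoxyphenyl)acetylide | [Li]C#Cc1ccc(OC)cc1 | intermediate (not isolated)
8 | rac-1-(2-hydroxy-4,6-dimethoxyphenyl)-3-(4-methoxyphenyl)prop-2-yn-1-ol (racemic; centre removed in step 5) | OC(C#Cc1ccc(OC)cc1)c1c(O)cc(OC)cc1OC | intermediate
9 | 1-(2-hydroxy-4,6-dimethoxyphenyl)-3-(4-methoxyphenyl)prop-2-yn-1-one | O=C(C#Cc1ccc(OC)cc1)c1c(O)cc(OC)cc1OC | intermediate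
10 | 7-(benzyloxy)-2-[4-(benzyloxy)phenyl]-6-[5,7-dimethoxy-2-(4-methoxyphenyl)-4-oxo-4H-chromen-3-yl]-5-methoxy-4H-chromen-4-one | COc1ccc(-c2oc3cc(OC)cc(OC)c3c(=O)c2-c2c(OCc3ccccc3)cc3oc(-c4ccc(OCc5ccccc5)cc4)cc(=O)c3c2OC)cc1 | intermediate
11 | 5,7-dihydroxy-6-[5-hydroxy-7-methoxy-2-(4-methoxyphenyl)-4-oxo-4H-chromen-3-yl]-2-(4-hydroxyphenyl)-4H-chromen-4-one (no stereocentre) | COc1ccc(-c2oc3cc(OC)cc(O)c3c(=O)c2-c2c(O)cc3oc(-c4ccc(O)cc4)cc(=O)c3c2O)cc1 | target

**Step count**
Total steps: 7. Longest linear sequence: 5 (1 → 2 → 3 → 4 → 10 → 11); the ynone branch (5 + 6 → 8 → 9) joins at step 6.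

**Three steps most likely to fail, with fallbacks**

Step 6 (annulative arylation) is the riskiest. Base-mediated oxa-Michael closure of 9 to 5,7-dimethoxy-2-(4-methoxyphenyl)chromen-4-one, without aryl transfer, can outrun the hindered arylpalladium pathway. The fallback sets out from iodide 4 and comes back at 10, building ring C of unit 1 around a preformed C–C bond by the deoxybenzoin route:
- Iodide 4 is used in a Pd-catalysed ketone α-arylation (Pd2(dba)3, XPhos = 2-dicyclohexylphosphino-2',4',6'-triisopropylbiphenyl, K3PO4, toluene, 100 °C) with 1-[2,4-dimethoxy-6-(methoxymethoxy)phenyl]ethan-1-one F1. F1 is made in one step from commercial 2'-hydroxy-4',6'-dimethoxyacetophenone with MOMCl and iPr2NEt.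
- The arylation gives the deoxybenzoin 2-{7-(benzyloxy)-2-[4-(benzyloxy)phenyl]-5-methoxy-4-oxo-4H-chromen-6-yl}-1-[2,4-dimethoxy-6-(methoxymethoxy)phenyl]ethan-1-one F2.
- HCl in MeOH removes the MOM group to give 2-{7-(benzyloxy)-2-[4-(benzyloxy)phenyl]-5-methoxy-4-oxo-4H-chromen-6-yl}-1-(2-hydroxy-4,6-dimethoxyphenyl)ethan-1-one F3.
- 4-Methoxybenzoyl chloride with DBU in pyridine at 90 °C O-aroylates F3 to 2-({7-(benzyloxy)-2-[4-(benzyloxy)phenyl]-5-methoxy-4-oxo-4H-chromen-6-yl}acetyl)-3,5-dimethoxyphenyl 4-methoxybenzoate F4.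
- F4 undergoes the Baker–Venkataraman acyl shift to 2-{7-(benzyloxy)-2-[4-(benzyloxy)phenyl]-5-methoxy-4-oxo-4H-chromen-6-yl}-1-(2-hydroxy-4,6-dimethoxyphenyl)-3-(4-methoxyphenyl)propane-1,3-dione F5, which cyclodehydrates (AcOH, cat. H2SO4 if needed) to 10.

Step 4 (acetylide addition to the unprotected salicylaldehyde) is the second risk. The lithium phenoxide of 6 is a poor electrophile, and the diol 8 is a highly ionisable 2,4,6-trioxygenated benzylic carbinol. The fallback sets out from aldehyde 6 and comes back at 9, carrying the phenol masked through the C–C bond formation and oxidation: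
- 6 with MOMCl and iPr2NEt gives 2,4-dimethoxy-6-(methoxymethoxy)benzaldehyde F6.
- Acetylide 7 (1.3 equiv, THF, −78 °C) adds to the now normally electrophilic aldehyde to give rac-1-[2,4-dimethoxy-6-(methoxymethoxy)phenyl]-3-(4-methoxyphenyl)prop-2-yn-1-ol F7.
- MnO2 gives 1-[2,4-dimethoxy-6-(methoxymethoxy)phenyl]-3-(4-methoxyphenyl)prop-2-yn-1-one F8.
- TsOH·H2O in MeOH at 40 °C releases 9 under acidic conditions, where the ynone does not undergo base-mediated closure.

Step 7 (one-pot BCl3 global deprotection) is the third risk. The crowded 5''-OMe may cleave incompletely, or the 7-OMe may be lost on prolonged exposure. The fallback sets out from 10 and comes back at 11, splitting the deprotection into two orthogonal operations: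
- Hydrogenolysis (H2, 1 atm, Pd/C, THF–MeOH, rt) removes only the benzyl ethers to give 6-[5,7-dimethoxy-2-(4-methoxyphenyl)-4-oxo-4H-chromen-3-yl]-7-hydroxy-2-(4-hydroxyphenyl)-5-methoxy-4H-chromen-4-one F9.
- MgI2·OEt2 (toluene–THF, 80 °C) then cleaves only the two carbonyl-chelated peri-methoxy groups to give 11.

**Further compounds**

F1 | step 6 | 1-[2,4-dimethoxy-6-(methoxymethoxy)phenyl]ethan-1-one | CC(=O)c1c(OCOC)cc(OC)cc1OC
F2 | step 6 | 2-{7-(benzyloxy)-2-[4-(benzyloxy)phenyl]-5-methoxy-4-oxo-4H-chromen-6-yl}-1-[2,4-dimethoxy-6-(methoxymethoxy)phenyl]ethan-1-one | COCOc1cc(OC)cc(OC)c1C(=O)Cc1c(OCc2ccccc2)cc2oc(-c3ccc(OCc4ccccc4)cc3)cc(=O)c2c1OC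
F3 | step 6 | 2-{7-(benzyloxy)-2-[4-(benzyloxy)phenyl]-5-methoxy-4-oxo-4H-chromen-6-yl}-1-(2-hydroxy-4,6-dimethoxyphenyl)ethan-1-one | COc1cc(O)c(C(=O)Cc2c(OCc3ccccc3)cc3oc(-c4ccc(OCc5ccccc5)cc4)cc(=O)c3c2OC)c(OC)c1
F4 | step 6 | 2-({7-(benzyloxy)-2-[4-(benzyloxy)phenyl]-5-methoxy-4-oxo-4H-chromen-6-yl}acetyl)-3,5-dimethoxyphenyl 4-methoxybenzoate | COc1ccc(C(=O)Oc2cc(OC)cc(OC)c2C(=O)Cc2c(OCc3ccccc3)cc3oc(-c4ccc(OCc5ccccc5)cc4)cc(=O)c3c2OC)cc1
F5 | step 6 | 2-{7-(benzyloxy)-2-[4-(benzyloxy)phenyl]-5-methoxy-4-oxo-4H-chromen-6-yl}-1-(2-hydroxy-4,6-dimethoxyphenyl)-3-(4-methoxyphenyl)propane-1,3-dione | COc1ccc(C(=O)C(C(=O)c2c(O)cc(OC)cc2OC)c2c(OCc3ccccc3)cc3oc(-c4ccc(OCc5ccccc5)cc4)cc(=O)c3c2OC)cc1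
F6 | step 4 | 2,4-dimethoxy-6-(methoxymethoxy)benzaldehyde | O=Cc1c(OCOC)cc(OC)cc1OC
F7 | step 4 | rac-1-[2,4-dimethoxy-6-(methoxymethoxy)phenyl]-3-(4-methoxyphenyl)prop-2-yn-1-ol | OC(C#Cc1ccc(OC)cc1)c1c(OCOC)cc(OC)cc1OC
F8 | step 4 | 1-[2,4-dimethoxy-6-(methoxymethoxy)phenyl]-3-(4-methoxyphenyl)prop-2-yn-1-one | O=C(C#Cc1ccc(OC)cc1)c1c(OCOC)cc(OC)cc1OC
F9 | step 7 | 6-[5,7-dimethoxy-2-(4-methoxyphenyl)-4-oxo-4H-chromen-3-yl]-7-hydroxy-2-(4-hydroxyphenyl)-5-methoxy-4H-chromen-4-one | COc1ccc(-c2oc3cc(OC)cc(OC)c3c(=O)c2-c2c(O)cc3oc(-c4ccc(O)cc4)cc(=O)c3c2OC)cc1
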